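Everything rests on cleaving the C5–O1 bond of the 1,2-dioxolane ring (O1–O2–C3–C4–C5). C5, the fully substituted ring carbon bonded to O1, a methyl group, C4 and the long chain, maps onto the stereocentre of (R)-linalool, except that its oxygen lies on the other side. An oxetane spanning C5–C4–C3 and built on linalool's own oxygen is therefore opened at C5 by hydrogen peroxide with inversion; one operation installs the (5S) C–OO bond and releases the C3 oxygen for later ring closure. The precursor is a 2,2,4-trisubstituted oxetane with a saturated silyloxyheptyl chain, carried as one C4 epimer so that any non-inverted material is a separable diastereomer.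

Key step: step 11

Remark: (R)-(−)-linalool of high enantiomeric purity is assumed to be purchased. The oxetane is deliberately used as the single (2R,4R) epimer, at the cost of one lipase resolution (step 4). Its secondary centre is erased in step 12, but until then it turns non-inverted material from step 11, and any material derived from ent-linalool, into a diastereomer that can be removed before it would become an enantiomeric impurity.

Step 1
Reactants: 1 (R)-linalool
Product: 3 (3R)-3,7-dimethyloct-6-ene-1,3-diol, via 9-BBN alkylborane 2 (not isolated)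
Conditions: 9-BBN (2.2 equiv), THF, 0 °C → rt; then NaBO3·4H2O, H2O, rt
Reagents that add atoms: sodium perborate, [Na+].[O-]B1OO1
Why: Hydroboration–oxidation, in which 9-BBN adds to the monosubstituted vinyl group far faster than to the trisubstituted alkene and places boron on the terminal carbon, while the tertiary stereocentre is not touched.

Step 2
Reactants: 3 (3R)-3,7-dimethyloct-6-ene-1,3-diol
Product: 4 (3R)-3-hydroxy-3,7-dimethyloct-6-enal
Conditions: TEMPO (0.1 equiv), PhI(OAc)2 (1.1 equiv), CH2Cl2, rt; NaHCO3 wash, used crude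
Reagents that add atoms: none
Why: Oxoammonium (TEMPO/PhI(OAc)2) oxidation, which converts only the primary alcohol, leaves the tertiary hydroxyl and the alkene alone, and gives a β-hydroxy aldehyde that is carried on crude to avoid dehydration.

Step 3
Reactants: 4 (3R)-3-hydroxy-3,7-dimethyloct-6-enal
Product: 5 (4R)-4,8-dimethylnon-7-ene-2,4-diol (both C2 epimers)
Conditions: 4 added to MeMgBr (2.5 equiv), THF, −78 → 0 °C; aq. NH4Cl
Reagents that add atoms: methylmagnesium bromide, C[Mg]Br
Why: Grignard addition, in which the first equivalent deprotonates the tertiary alcohol and the second adds to the aldehyde at low temperature, giving both C2 epimers because the quaternary centre offers no useful 1,3-induction.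

Step 4
Reactants: 5 (4R)-4,8-dimethylnon-7-ene-2,4-diol (both C2 epimers)
Product: 6 (2S,4R)-4,8-dimethylnon-7-ene-2,4-diol
Conditions: immobilised Candida antarctica lipase B (Novozym 435), vinyl acetate (3 equiv), MTBE, 30 °C, stopped just past half conversion; chromatography
Reagents that add atoms: none
Why: Lipase-catalysed kinetic resolution by transesterification, in which the enzyme acetylates the (2R) methyl carbinol, as expected from its usual preference for secondary alcohols, and leaves the (2S,4R) diol, so that C2 is selected and not created, and the tertiary hydroxyl is not acylated.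

Step 5
Reactants: 6 (2S,4R)-4,8-dimethylnon-7-ene-2,4-diol
Product: 8 (2R,4R)-2,4-dimethyl-2-(4-methylpent-3-en-1-yl)oxetane, via secondary monotosylate 7 (not isolated)
Conditions: n-BuLi (1.0 equiv), THF, 0 °C; TsCl (1.0 equiv), 0 °C → rt; n-BuLi (1.05 equiv), 0 → 60 °C
Reagents that add atoms: none
Why: One-pot monosulfonylation and Williamson-type 4-exo-tet closure, in which the secondary hydroxyl is tosylated selectively and the tertiary lithium alkoxide displaces the tosylate with inversion, so the (2S) carbinol becomes the (4R) oxetane carbon while the tertiary C–O bond, and with it the linalool centre, is retained.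

Step 6
Reactants: 8 (2R,4R)-2,4-dimethyl-2-(4-methylpent-3-en-1-yl)oxetane
Product: 10 3-[(2R,4R)-2,4-dimethyloxetan-2-yl]propanal, via secondary ozonide 9 (not isolated)
Conditions: O3, CH2Cl2, −78 °C; then Me2S, −78 °C → rt
Reagents that add atoms: ozone, [O-][O+]=O
Why: Ozonolysis with reductive work-up, which cleaves the only alkene while the oxetane is inert to ozone at −78 °C, and neither stereocentre is affected.

Step 7
Reactants: 11 4-bromobutan-1-ol
Product: 12 tert-butyl(4-bromobutoxy)diphenylsilane
Conditions: TBDPSCl (1.05 equiv), imidazole (1.5 equiv), CH2Cl2, 0 °C → rt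
Reagents that add atoms: tert-butyl(chloro)diphenylsilane, CC(C)(C)[Si](Cl)(c1ccccc1)c1ccccc1
Why: Silylation of a primary alcohol, which is faster at 0 °C than cyclisation of the bromo alcohol and installs an ether robust enough for the silyl triflate, TiCl4 and acidic methanol used later.

Step 8
Reactants: 12 tert-butyl(4-bromobutoxy)diphenylsilane
Product: 13 {4-[(tert-butyldiphenylsilyl)oxy]butyl}triphenylphosphonium bromide
Conditions: PPh3 (1.1 equiv), MeCN, reflux
Reagents that add atoms: triphenylphosphine, c1ccc(cc1)P(c1ccccc1)c1ccccc1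
Why: SN2 quaternisation of triphenylphosphine by an unhindered primary bromide under neutral conditions that the silyl ether tolerates.

Step 9
Reactants: 13 {4-[(tert-butyldiphenylsilyl)oxy]butyl}triphenylphosphonium bromide; 10 3-[(2R,4R)-2,4-dimethyloxetan-2-yl]propanal
Product: 15 tert-butyl({(4Z)-7-[(2R,4R)-2,4-dimethyloxetan-2-yl]hept-4-en-1-yl}oxy)diphenylsilane, via phosphonium ylide 14 (not isolated)
Conditions: NaHMDS (1.05 equiv), THF, −78 → 0 °C; then 10, −78 °C → rt
Reagents that add atoms: none
Why: Wittig olefination with a non-stabilised ylide, which should give mainly the Z alkene (its geometry is irrelevant because it is hydrogenated next) and leaves the base-stable oxetane intact.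

Step 10
Reactants: 15 tert-butyl({(4Z)-7-[(2R,4R)-2,4-dimethyloxetan-2-yl]hept-4-en-1-yl}oxy)diphenylsilane
Product: 16 tert-butyl({7-[(2R,4R)-2,4-dimethyloxetan-2-yl]heptyl}oxy)diphenylsilane
Conditions: H2 (1 atm), 10% Pd/C, EtOAc, rt
Reagents that add atoms: none
Why: Heterogeneous catalytic hydrogenation of a disubstituted alkene, which spares the oxetane (no benzylic C–O bond) and the silyl ether and completes every reduction before an O–O bond exists.

Step 11
Reactants: 16 tert-butyl({7-[(2R,4R)-2,4-dimethyloxetan-2-yl]heptyl}oxy)diphenylsilane; 17 hydrogen peroxide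
Product: 18 (2R,4S)-11-[(tert-butyldiphenylsilyl)oxy]-4-hydroperoxy-4-methylundecan-2-ol
Conditions: anhydrous H2O2 in Et2O (10 equiv), TMSOTf (0.3 equiv), Et2O, −78 → −40 °C; aq. NaHCO3; chromatography
Reagents that add atoms: none
Why: Catalytic TMSOTf activates the ring oxygen and polarises the bond to the fully substituted oxetane carbon, the only position able to bear positive charge, and hydrogen peroxide enters anti to the departing oxygen before the ion pair separates, so that relief of ring strain pays for a borderline SN2 substitution at a quaternary centre. The closest known reaction type is the Lewis acid-promoted perhydrolysis of 2,2-disubstituted oxetanes to 3-hydroperoxy alkanols, which proceeds with predominant inversion. No ring is closed: the four-membered ring is opened and its oxygen remains as the C2 carbinol of 18. The new (4S) centre is controlled by the (2R) oxetane carbon through backside attack, that is, by the stereocentre of linalool. The step needs attack at the quaternary and not the secondary ring carbon, which the greater cation-stabilising ability of the quaternary carbon should secure, and it needs inversion in place of free-cation scrambling, which ether as solvent, −78 °C and a large excess of peroxide favour. Any non-inverted (2R,4R) material is a diastereomer of 18, because the carbinol centre is fixed, and is removed by chromatography.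

Step 12
Reactants: 18 (2R,4S)-11-[(tert-butyldiphenylsilyl)oxy]-4-hydroperoxy-4-methylundecan-2-ol
Product: 20 (5S)-5-{7-[(tert-butyldiphenylsilyl)oxy]heptyl}-3,5-dimethyl-1,2-dioxolan-3-ol (C3 anomers), via hydroperoxy ketone 19 (not isolated)
Conditions: Dess–Martin periodinane (1.3 equiv), NaHCO3, CH2Cl2, 0 °C
Reagents that add atoms: none
Why: Dess–Martin oxidation of the secondary carbinol, in which the tertiary hydroperoxide has no α-hydrogen and should only exchange reversibly at iodine, after which ketone 19 closes spontaneously by 5-exo-trig hemiperketalisation, leaving C5 untouched and giving a C3 hemiketal centre whose configuration is of no consequence.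

Step 13
Reactants: 20 (5S)-5-{7-[(tert-butyldiphenylsilyl)oxy]heptyl}-3,5-dimethyl-1,2-dioxolan-3-ol (C3 anomers)
Product: 21 tert-butyl({7-[(3S)-5-methoxy-3,5-dimethyl-1,2-dioxolan-3-yl]heptyl}oxy)diphenylsilane (C5 anomers)
Conditions: CSA (0.1 equiv), MeOH, 3 Å MS, 0 °C → rt
Reagents that add atoms: methanol, CO
Why: Acid-catalysed ketalisation of the peroxy hemiketal through the peroxycarbenium ion, under conditions a primary TBDPS ether survives, with an anomer ratio that does not matter because the same carbon is ionised again in the next step.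

Step 14
Reactants: 21 tert-butyl({7-[(3S)-5-methoxy-3,5-dimethyl-1,2-dioxolan-3-yl]heptyl}oxy)diphenylsilane (C5 anomers); 22 1-(tert-butyldimethylsilyloxy)-1-methoxyethene
Product: 23 methyl 2-[(3R,5S)-5-{7-[(tert-butyldiphenylsilyl)oxy]heptyl}-3,5-dimethyl-1,2-dioxolan-3-yl]acetate
Conditions: 22 (3 equiv), TiCl4 (1.1 equiv), CH2Cl2, −78 °C; aq. NaHCO3; chromatographic separation from the C3 epimer
Reagents that add atoms: none
Why: Lewis acid-mediated displacement of a 3-alkoxy-1,2-dioxolane (Mukaiyama-type addition of a silyl ketene acetal to a peroxycarbenium ion), in which attack anti to the heptyl chain and syn to the C5 methyl gives the (3R) centre, but, because methyl and primary alkyl differ little in size, both C3 epimers are expected and 23 is isolated by chromatography with its relative configuration to be confirmed by NOE.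

Step 15
Reactants: 23 methyl 2-[(3R,5S)-5-{7-[(tert-butyldiphenylsilyl)oxy]heptyl}-3,5-dimethyl-1,2-dioxolan-3-yl]acetate
Product: 24 methyl 2-[(3R,5S)-5-(7-hydroxyheptyl)-3,5-dimethyl-1,2-dioxolan-3-yl]acetate
Conditions: HF·pyridine, pyridine, THF, 0 °C → rt
Reagents that add atoms: none
Why: Fluoride-mediated desilylation under acidic, non-basic conditions, chosen because the dioxolane acetate tolerates acid but could open by E1cB elimination under basic fluoride.

Step 16
Reactants: 24 methyl 2-[(3R,5S)-5-(7-hydroxyheptyl)-3,5-dimethyl-1,2-dioxolan-3-yl]acetate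
Product: 25 methyl 2-[(3R,5S)-3,5-dimethyl-5-(7-oxoheptyl)-1,2-dioxolan-3-yl]acetate
Conditions: Dess–Martin periodinane (1.2 equiv), NaHCO3, CH2Cl2, 0 °C → rt
Reagents that add atoms: none
Why: Dess–Martin oxidation of a primary alcohol to the aldehyde, to which a fully substituted dialkyl peroxide and a methyl ester are inert.

Step 17
Reactants: 25 methyl 2-[(3R,5S)-3,5-dimethyl-5-(7-oxoheptyl)-1,2-dioxolan-3-yl]acetate
Product: 26 methyl 2-{(3R,5S)-3,5-dimethyl-5-[(7E)-9-oxonon-7-en-1-yl]-1,2-dioxolan-3-yl}acetate
Conditions: Ph3P=CHCHO (1.3 equiv), toluene, 70 °C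
Reagents that add atoms: (triphenylphosphoranylidene)acetaldehyde, O=CC=P(c1ccccc1)(c1ccccc1)c1ccccc1
Why: Wittig reaction with a stabilised ylide, which is E-selective, reacts with the aldehyde and not the ester, does not reduce the dialkyl peroxide as a free phosphine would, and is kept to a small excess to suppress a second homologation.

Step 18
Reactants: 27 (Z)-hex-3-en-1-ol
Product: 28 5-{[(3Z)-hex-3-en-1-yl]sulfanyl}-1-phenyl-1H-tetrazole
Conditions: 1-phenyl-1H-tetrazole-5-thiol (1.2 equiv), PPh3, DIAD, THF, 0 °C → rt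
Reagents that add atoms: 1-phenyl-1H-tetrazole-5-thiol, Sc1nnnn1-c1ccccc1
Why: Mitsunobu thioetherification of a primary alcohol with an acidic heteroaryl thiol, which leaves the Z alkene unchanged.

Step 19
Reactants: 28 5-{[(3Z)-hex-3-en-1-yl]sulfanyl}-1-phenyl-1H-tetrazole
Product: 29 5-{[(3Z)-hex-3-en-1-yl]sulfonyl}-1-phenyl-1H-tetrazole
Conditions: (NH4)6Mo7O24·4H2O (0.1 equiv), 30% aq. H2O2 (5 equiv), EtOH, 0 °C → rt
Reagents that add atoms: hydrogen peroxide (17), OO
Why: Molybdate-catalysed oxidation of the sulfide to the sulfone, conditions under which an isolated disubstituted alkene is not epoxidised.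

Step 20
Reactants: 29 5-{[(3Z)-hex-3-en-1-yl]sulfonyl}-1-phenyl-1H-tetrazole; 26 methyl 2-{(3R,5S)-3,5-dimethyl-5-[(7E)-9-oxonon-7-en-1-yl]-1,2-dioxolan-3-yl}acetate
Product: 31 methyl 2-{(3R,5S)-3,5-dimethyl-5-[(7E,9E,12Z)-pentadeca-7,9,12-trien-1-yl]-1,2-dioxolan-3-yl}acetate, via potassium sulfonyl carbanion 30 (not isolated)
Conditions: 29 (1.3 equiv), KHMDS (1.25 equiv), DME, −78 °C; then 26, −78 → −20 °C; aq. NH4Cl
Reagents that add atoms: none
Why: Julia–Kocienski olefination, in which the pre-formed sulfonyl carbanion adds to the enal and Smiles rearrangement with loss of SO2 and tetrazolate should give the new 9E alkene, without isomerising the 7E and 12Z alkenes and, at −78 °C with no free amide base, faster than the ester α-CH2 is deprotonated.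

Compound list
1 | (R)-linalool | CC(C)=CCC[C@](O)(C)C=C | starting material
2 | 9-[(3S)-3-hydroxy-3,7-dimethyloct-6-en-1-yl]-9-borabicyclo[3.3.1]nonane (hydroxyl drawn free) | CC(C)=CCC[C@](O)(C)CCB1C2CCCC1CCC2 | intermediate
3 | (3R)-3,7-dimethyloct-6-ene-1,3-diol | CC(C)=CCC[C@](O)(C)CCO | intermediate
4 | (3R)-3-hydroxy-3,7-dimethyloct-6-enal | CC(C)=CCC[C@](O)(C)CC=O | intermediate
5 | (4R)-4,8-dimethylnon-7-ene-2,4-diol, both C2 epimers | CC(C)=CCC[C@](O)(C)CC(C)O | intermediate
6 | (2S,4R)-4,8-dimethylnon-7-ene-2,4-diol | CC(C)=CCC[C@](O)(C)C[C@H](C)O | intermediate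
7 | (2S,4R)-4-hydroxy-4,8-dimethylnon-7-en-2-yl 4-methylbenzenesulfonate | CC(C)=CCC[C@](O)(C)C[C@H](C)OS(=O)(=O)c1ccc(C)cc1 | intermediate
8 | (2R,4R)-2,4-dimethyl-2-(4-methylpent-3-en-1-yl)oxetane | CC(C)=CCC[C@]1(C)C[C@@H](C)O1 | intermediate
9 | 3-{2-[(2R,4R)-2,4-dimethyloxetan-2-yl]ethyl}-5,5-dimethyl-1,2,4-trioxolane | CC1(C)OOC(CC[C@]2(C)C[C@@H](C)O2)O1 | intermediate
10 | 3-[(2R,4R)-2,4-dimethyloxetan-2-yl]propanal | O=CCC[C@]1(C)C[C@@H](C)O1 | intermediate
11 | 4-bromobutan-1-ol | OCCCCBr | starting material
12 | tert-butyl(4-bromobutoxy)diphenylsilane | CC(C)(C)[Si](c1ccccc1)(c1ccccc1)OCCCCBr | intermediate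
13 | {4-[(tert-butyldiphenylsilyl)oxy]butyl}triphenylphosphonium bromide | CC(C)(C)[Si](c1ccccc1)(c1ccccc1)OCCCC[P+](c1ccccc1)(c1ccccc1)c1ccccc1.[Br-] | intermediate
14 | {4-[(tert-butyldiphenylsilyl)oxy]butylidene}triphenylphosphorane | CC(C)(C)[Si](c1ccccc1)(c1ccccc1)OCCCC=P(c1ccccc1)(c1ccccc1)c1ccccc1 | intermediate
15 | tert-butyl({(4Z)-7-[(2R,4R)-2,4-dimethyloxetan-2-yl]hept-4-en-1-yl}oxy)diphenylsilane | CC(C)(C)[Si](c1ccccc1)(c1ccccc1)OCCC/C=C\CC[C@]1(C)C[C@@H](C)O1 | intermediate
16 | tert-butyl({7-[(2R,4R)-2,4-dimethyloxetan-2-yl]heptyl}oxy)diphenylsilane | CC(C)(C)[Si](c1ccccc1)(c1ccccc1)OCCCCCCC[C@]1(C)C[C@@H](C)O1 | intermediate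
17 | hydrogen peroxide | OO | starting material
18 | (2R,4S)-11-[(tert-butyldiphenylsilyl)oxy]-4-hydroperoxy-4-methylundecan-2-ol | CC(C)(C)[Si](c1ccccc1)(c1ccccc1)OCCCCCCC[C@](C)(OO)C[C@@H](C)O | intermediate
19 | (4S)-11-[(tert-butyldiphenylsilyl)oxy]-4-hydroperoxy-4-methylundecan-2-one | CC(C)(C)[Si](c1ccccc1)(c1ccccc1)OCCCCCCC[C@](C)(OO)CC(C)=O | intermediate
20 | (5S)-5-{7-[(tert-butyldiphenylsilyl)oxy]heptyl}-3,5-dimethyl-1,2-dioxolan-3-ol, C3 anomers | CC(C)(C)[Si](c1ccccc1)(c1ccccc1)OCCCCCCC[C@@]1(C)CC(C)(O)OO1 | intermediate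
21 | tert-butyl({7-[(3S)-5-methoxy-3,5-dimethyl-1,2-dioxolan-3-yl]heptyl}oxy)diphenylsilane, C5 anomers | CC(C)(C)[Si](c1ccccc1)(c1ccccc1)OCCCCCCC[C@@]1(C)CC(C)(OC)OO1 | intermediate
22 | 1-(tert-butyldimethylsilyloxy)-1-methoxyethene | C=C(OC)O[Si](C)(C)C(C)(C)C | starting material
23 | methyl 2-[(3R,5S)-5-{7-[(tert-butyldiphenylsilyl)oxy]heptyl}-3,5-dimethyl-1,2-dioxolan-3-yl]acetate | CC(C)(C)[Si](c1ccccc1)(c1ccccc1)OCCCCCCC[C@@]1(C)C[C@](C)(CC(=O)OC)OO1 | intermediate
24 | methyl 2-[(3R,5S)-5-(7-hydroxyheptyl)-3,5-dimethyl-1,2-dioxolan-3-yl]acetate | OCCCCCCC[C@@]1(C)C[C@](C)(CC(=O)OC)OO1 | intermediate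
25 | methyl 2-[(3R,5S)-3,5-dimethyl-5-(7-oxoheptyl)-1,2-dioxolan-3-yl]acetate | O=CCCCCCC[C@@]1(C)C[C@](C)(CC(=O)OC)OO1 | intermediate
26 | methyl 2-{(3R,5S)-3,5-dimethyl-5-[(7E)-9-oxonon-7-en-1-yl]-1,2-dioxolan-3-yl}acetate | O=C/C=C/CCCCCC[C@@]1(C)C[C@](C)(CC(=O)OC)OO1 | intermediate
27 | (Z)-hex-3-en-1-ol | CC/C=C\CCO | starting material
28 | 5-{[(3Z)-hex-3-en-1-yl]sulfanyl}-1-phenyl-1H-tetrazole | CC/C=C\CCSc1nnnn1-c1ccccc1 | intermediate
29 | 5-{[(3Z)-hex-3-en-1-yl]sulfonyl}-1-phenyl-1H-tetrazole | CC/C=C\CCS(=O)(=O)c1nnnn1-c1ccccc1 | intermediate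
30 | potassium (3Z)-1-[(1-phenyl-1H-tetrazol-5-yl)sulfonyl]hex-3-en-1-ide | CC/C=C\C[CH-]S(=O)(=O)c1nnnn1-c1ccccc1.[K+] | intermediate
31 | methyl 2-{(3R,5S)-3,5-dimethyl-5-[(7E,9E,12Z)-pentadeca-7,9,12-trien-1-yl]-1,2-dioxolan-3-yl}acetate | CC/C=C\C/C=C/C=C/CCCCCC[C@@]1(C)C[C@](C)(CC(=O)OC)OO1 | target

Total step count: 20. Longest linear sequence: 16 steps (steps 1–6, 9–17 and 20).

Steps most likely to fail

Step 11. The substitution may run through a free tertiary cation instead of within the ion pair, eroding configuration at the new peroxide carbon. The peroxide may also attack the secondary ring carbon, or the product hydroperoxide may be alkylated a second time by activated oxetane. The fallback replaces the ionic opening by radical peroxidation with diastereomer separation; it sets out from 16 and returns at 18. Oxetane 16 is isomerised with a catalytic perfluoroaryl Lewis acid (Al(C6F5)3 or B(C6F5)3, toluene) to the homoallylic alcohol (2R)-11-[(tert-butyldiphenylsilyl)oxy]-4-methylideneundecan-2-ol F1. Any internal alkene isomer is equally acceptable, since all lead to the same tertiary radical. Isayama–Mukaiyama hydroperoxysilylation (Co(acac)2 cat., O2, Et3SiH, ClCH2CH2Cl) should then give the tertiary silyl peroxide as both C4 epimers, which are diastereomers because the (2R) carbinol is fixed. The required isomer, (2R,4S)-11-[(tert-butyldiphenylsilyl)oxy]-4-methyl-4-[(triethylsilyl)peroxy]undecan-2-ol F2, is separated and its O–Si bond cleaved (AcOH, THF, H2O) to give 18. Stereocontrol then rests on separation and not on inversion.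

Step 12. The free hydroperoxide may be consumed by the iodine(V) oxidant, through ligand exchange followed by radical or cationic decomposition, before or alongside oxidation of the carbinol. The fallback masks the hydroperoxide temporarily; it sets out from 18 and returns at 21. 2-Methoxypropene and catalytic PPTS (CH2Cl2, 0 °C) convert the hydroperoxide into the peroxyketal (2R,4S)-11-[(tert-butyldiphenylsilyl)oxy]-4-[(2-methoxypropan-2-yl)peroxy]-4-methylundecan-2-ol F3. Should the carbinol also be acetalised, that far more labile acetal is removed selectively with PPTS in methanol at 0 °C. Dess–Martin oxidation then gives (4S)-11-[(tert-butyldiphenylsilyl)oxy]-4-[(2-methoxypropan-2-yl)peroxy]-4-methylundecan-2-one F4. CSA in methanol removes the peroxyketal, and the liberated hydroperoxy ketone cyclises and is ketalised in the same flask to 21.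

Step 14. Facial selectivity at the planar peroxycarbenium carbon may be poor, since the methyl and primary alkyl groups at C5 differ little, and the Lewis acid may fragment the peroxycarbenium ion. The fallback forms the C3–O2 bond by conjugate addition instead of forming the C3–C bond; it sets out from 18 and returns at 23. Compound 18 is taken through F3 to ketone F4 as described for step 12. Horner–Wadsworth–Emmons olefination (trimethyl phosphonoacetate, NaH, THF) gives methyl (2E,5S)-12-[(tert-butyldiphenylsilyl)oxy]-5-[(2-methoxypropan-2-yl)peroxy]-3,5-dimethyldodec-2-enoate F5. Aqueous acetic acid frees the hydroperoxide to give methyl (2E,5S)-12-[(tert-butyldiphenylsilyl)oxy]-5-hydroperoxy-3,5-dimethyldodec-2-enoate F6. Et2NH in CF3CH2OH then effects the 5-exo-trig intramolecular oxa-Michael addition to 23 and its C3 epimer. Because this closure is reversible under the basic conditions, the separated unwanted epimer can be resubmitted and re-equilibrated, which the peroxycarbenium route does not allow.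

Further compounds
F1 | step 11 | (2R)-11-[(tert-butyldiphenylsilyl)oxy]-4-methylideneundecan-2-ol | CC(C)(C)[Si](c1ccccc1)(c1ccccc1)OCCCCCCCC(=C)C[C@@H](C)O
F2 | step 11 | (2R,4S)-11-[(tert-butyldiphenylsilyl)oxy]-4-methyl-4-[(triethylsilyl)peroxy]undecan-2-ol | CC(C)(C)[Si](c1ccccc1)(c1ccccc1)OCCCCCCC[C@](C)(OO[Si](CC)(CC)CC)C[C@@H](C)O
F3 | step 12 | (2R,4S)-11-[(tert-butyldiphenylsilyl)oxy]-4-[(2-methoxypropan-2-yl)peroxy]-4-methylundecan-2-ol | CC(C)(C)[Si](c1ccccc1)(c1ccccc1)OCCCCCCC[C@](C)(OOC(C)(C)OC)C[C@@H](C)O
F4 | step 12 | (4S)-11-[(tert-butyldiphenylsilyl)oxy]-4-[(2-methoxypropan-2-yl)peroxy]-4-methylundecan-2-one | CC(C)(C)[Si](c1ccccc1)(c1ccccc1)OCCCCCCC[C@](C)(OOC(C)(C)OC)CC(C)=O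
F5 | step 14 | methyl (2E,5S)-12-[(tert-butyldiphenylsilyl)oxy]-5-[(2-methoxypropan-2-yl)peroxy]-3,5-dimethyldodec-2-enoate | CC(C)(C)[Si](c1ccccc1)(c1ccccc1)OCCCCCCC[C@](C)(OOC(C)(C)OC)C/C(C)=C/C(=O)OC
F6 | step 14 | methyl (2E,5S)-12-[(tert-butyldiphenylsilyl)oxy]-5-hydroperoxy-3,5-dimethyldodec-2-enoate | CC(C)(C)[Si](c1ccccc1)(c1ccccc1)OCCCCCCC[C@](C)(OO)C/C(C)=C/C(=O)OC
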